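(The runs are calculated with made-up constants, noise included.)

The target readings in the red flask, which is the flask asked about, climb and then stop rising. You read 28.8% at 20.0 h and 27.6% at 30.0 h, a drop of 1.2 percentage points against a scatter of 1 point. So treat the two readings as one level, and keep books on starting material, which I take as the limiting reagent.

common to all: starting material 10 mM

| flask | partner | capture agent | temperature | remark | time |
|---|---|---|---|---|---|
| red | 10 mM | 0.50 mM | 0 °C | the very flask that is asked about, followed so far |  |
| violet | 10 mM | 0.50 mM | −5 °C | run made earlier |  |
| flask | 10.0 mM | 0.500 mM | 0 °C |  | 2.0 d |

- red (time / h: target / %): 4.00: 15.2; 10.0: 24.9; 20.0: 28.8; 30.0: 27.6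
- violet (time / h: target / %): 4.00: 10.8; 10.0: 22.4; 20.0: 30.9; 30.0: 33.9

(standard deviation of a reading: 1 percentage point)

- Wednesday's: change nothing and wait 25 h more
- Tuesday's: at 2.0 d raise the temperature by 10 K, then wait 25 h
- Thursday's: at 2.0 d take out 90% of the target then present, then wait 25 h
- Saturday's: at 2.0 d add partner, 50.0% of the amount charged, then wait 25 h

* target, in percent of the starting material first charged, at 2.0 d
* the option that brings most further target ("none" if no option brings more than 2 percentage points) (Wednesday's / Tuesday's / Thursday's / Saturday's / none)
* target present, with what was taken out counted in, in percent of the starting material first charged, after Wednesday's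
* target present, with what was taken out counted in, in percent of the starting material first charged, after Saturday's

- removed target is counted in
- additions bring no volume worth counting

This reckoning is my own. Let y be the level, the mean of those two readings, as a share of the starting material charged:

y = 28.2%

I assume each unit of capture agent holds one unit of starting material, so its entry κ is at most:

κ = cT/cA = 5.00%

Subtract both entries from the charge:

U = 1 − y − κ = 66.8%

This U is the unbooked share, the part of the charge standing in neither entry. Next, if each target costs one partner, the partner left, as a share of its own charge, is:

p = 1 − y·cA/cB = 71.8%

So, on this count, the red flask still holds partner while its last two target readings agree within their scatter. Could U still be on its way to target? The first two red readings, taken as an exponential approach to y, give a time constant, which carries their scatter: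

τ = 4.38 h

The time 2.0 d is longer than τ, by a factor of 11.0. I therefore book U as lost to something that gives no target. My answers are y for "now", for Wednesday's and for Saturday's, and none for the best option, since I expect no gain above 2 points.

The forecast differs from this on Saturday's and on the best option. It gives 28.3% (25.5% to 30%) for now, 28% for Wednesday's and 24% for Saturday's. It names Thursday's as best, holding that “Removing target lets the remaining partner go to starting material”.

The flask gives 28.0%, and 28.0% and 28.0% after Wednesday's and Saturday's. The best option is none, with 0 points from Thursday's and 0 points from Tuesday's. At 48.0 h the flask holds 5.00% trapped intermediate, the entry κ, and 67.0% decomposed reagent, the entry U held open.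

    starting material → open intermediate (k = 5.70 × 10⁻⁴ /s, Ea = 90.0 kJ/mol)
    open intermediate + capture agent → trapped intermediate (k = 0.160 /M/s, Ea = 43.0 kJ/mol)
    open intermediate → decomposed reagent (k = 4.70 × 10⁻⁵ /s, Ea = 83.0 kJ/mol)
    partner + open intermediate → target (k = 0.00230 /M/s, Ea = 48.0 kJ/mol)
    (constants at 0 °C)

Now charge 25 mM of starting material, other charges held. This neighbouring flask gives 23.9% target. Its books read κ = 2.00% and U = 74.1%, and it stores 2.00% trapped intermediate and 74.1% decomposed reagent. Partner there is charged at 0.400 equiv to starting material; p comes to 40.4%, and the neighbouring flask ends with 40% of its partner.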